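**Plan**
1. Ring A is lettered C(a) (bears the chain), C(b) (CH), C(c) (bears the aryl ether oxygen), C(d) (bears methoxy), C(e) and C(f) (both CH). The vicinal oxygens on C(c) and C(d) make C(b)–C(c)–C(d)–C(e) a 2-aryloxy-3-methoxybutadiene, and the chain para to methoxy makes C(a) and C(f) the two carbons of an alkynyl ketone.
2. Retrosynthesis: with a ketone written at C1, a ketal at C3 and the phenol masked as its methoxymethyl ether, ring A is cut at C(a)–C(b) and C(e)–C(f). This also opens the 15-membered ring and leaves a ring B aryl dienyl ether with a terminal ynone at the chain end.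
3. Further cuts: diene to aryl 2-methoxyacrylate (ester methylenation) to phenol; ynone to C1 aldehyde plus acetylide; chain at C6=C7 (Wittig) between a ring B aldehyde and a C1–C6 ketal phosphonium salt.
4. Forward order: ring B aldehyde (steps 1–3) and phosphonium salt (steps 4–8) are joined and hydrogenated (9, 10). The diene is installed (11–13) and the ynone made (14–17). Ring A and the macrocycle then arise together (18), and C1 is deoxygenated and the masks removed (19–21).
5. Stereochemistry: the target has no stereocentre. The carbinol centres of 24 and 28 are racemic and transient, and the alkene geometry of 16 is erased by hydrogenation.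

Key step: step 18

Remark: the heptane chain is numbered C1 (on ring A) to C7 (on ring B), C3 being the ketone carbon of the target. The cyclophane is taken as conformationally mobile, so no planar chirality has to be controlled.

**Step 1**
Reactants: 1 2-methoxyresorcinol
Product: 3 2,4-dihydroxy-3-methoxybenzaldehyde, via aryl iminium chloride 2 (not isolated)
Conditions: POCl3, DMF, MeCN, 0 °C → rt; then H2O, 50 °C
Reagents that add atoms: N,N-dimethylformamide CN(C)C=O; water O
Why: Vilsmeier–Haack formylation attacks C4/C6 (equivalent by symmetry, ortho to one hydroxyl and para to the other), and hydrolysis of the iminium salt frees the aldehyde.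

**Step 2**
Reactants: 3 2,4-dihydroxy-3-methoxybenzaldehyde
Product: 4 4-(benzyloxy)-2-hydroxy-3-methoxybenzaldehyde
Conditions: BnBr (1.05 equiv), NaHCO3, KI (cat.), MeCN, 60 °C
Reagents that add atoms: benzyl bromide BrCc1ccccc1
Why: Williamson etherification under bicarbonate should alkylate only the 4-hydroxyl, which is the more acidic one (para to formyl) and is not tied up in the hydrogen bond to the carbonyl that deactivates the 2-hydroxyl.

**Step 3**
Reactants: 4 4-(benzyloxy)-2-hydroxy-3-methoxybenzaldehyde
Product: 5 4-(benzyloxy)-3-methoxy-2-(methoxymethoxy)benzaldehyde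
Conditions: NaH, DMF, 0 °C; then MOMCl, 0 °C → rt
Reagents that add atoms: chloromethyl methyl ether COCCl
Why: Williamson-type alkylation of the preformed sodium phenoxide with the reactive chloromethyl ether overcomes chelation and crowding at the 2-hydroxyl; the resulting acetal ether withstands base and hydrogenation and falls only in the final acid step.

**Step 4**
Reactants: 6 4-chlorobutanoyl chloride; 7 Meldrum's acid
Product: 9 methyl 6-chloro-3-oxohexanoate, via acyl Meldrum's acid 8 (not isolated)
Conditions: pyridine, CH2Cl2, 0 °C → rt; then MeOH, reflux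
Reagents that add atoms: methanol CO
Why: C-acylation of Meldrum's acid followed by methanolysis with loss of acetone and CO2 is the standard acyl Meldrum's acid route to β-keto esters and leaves the primary chloride untouched.

**Step 5**
Reactants: 9 methyl 6-chloro-3-oxohexanoate
Product: 10 methyl 2-[2-(3-chloropropyl)-1,3-dioxolan-2-yl]acetate
Conditions: HOCH2CH2OH, TsOH·H2O (cat.), benzene, reflux, Dean–Stark
Reagents that add atoms: ethylene glycol OCCO
Why: acid-catalysed ketalisation with azeotropic water removal is routine for β-keto esters, and placing the C3 ketal on this small fragment keeps acid away from every later acid-sensitive intermediate.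

**Step 6**
Reactants: 10 methyl 2-[2-(3-chloropropyl)-1,3-dioxolan-2-yl]acetate
Product: 11 2-[2-(3-chloropropyl)-1,3-dioxolan-2-yl]ethanol
Conditions: LiBH4, THF, MeOH (1 equiv), 0 °C → rt
Reagents that add atoms: none
Why: LiBH4 reduces the ester to the primary alcohol and does not touch the primary chloride or the ketal.

**Step 7**
Reactants: 11 2-[2-(3-chloropropyl)-1,3-dioxolan-2-yl]ethanol
Product: 12 tert-butyl{2-[2-(3-chloropropyl)-1,3-dioxolan-2-yl]ethoxy}dimethylsilane
Conditions: TBSCl, imidazole, CH2Cl2, rt
Reagents that add atoms: tert-butyldimethylsilyl chloride CC(C)(C)[Si](C)(C)Cl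
Why: standard silylation masks the C1 alcohol as an ether that is inert to ylide base, hydrogenation, carbodiimide and Cp2Ti=CH2 and is later removed by fluoride without acid.

**Step 8**
Reactants: 12 tert-butyl{2-[2-(3-chloropropyl)-1,3-dioxolan-2-yl]ethoxy}dimethylsilane
Product: 14 {3-[2-(2-{[tert-butyl(dimethyl)silyl]oxy}ethyl)-1,3-dioxolan-2-yl]propyl}triphenylphosphonium iodide, via alkyl iodide 13 (not isolated)
Conditions: NaI, PPh3, NaHCO3 (acid scavenger), MeCN, reflux
Reagents that add atoms: sodium iodide [Na+].[I-]; triphenylphosphine c1ccc(cc1)P(c1ccccc1)c1ccccc1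
Why: Finkelstein exchange to the iodide in the flask followed by SN2 quaternisation of triphenylphosphine is the usual way to phosphonium salts from ketal-bearing primary chlorides.

**Step 9**
Reactants: 14 phosphonium iodide; 5 4-(benzyloxy)-3-methoxy-2-(methoxymethoxy)benzaldehyde
Product: 16 1-(benzyloxy)-4-[(1Z)-4-{2-[2-(tert-butyldimethylsilyloxy)ethyl]-1,3-dioxolan-2-yl}but-1-en-1-yl]-2-methoxy-3-(methoxymethoxy)benzene, via phosphonium ylide 15 (not isolated)
Conditions: KN(SiMe3)2, THF, −78 °C; then 5, −78 °C → rt
Reagents that add atoms: none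
Why: Wittig olefination of the unstabilised ylide with the aromatic aldehyde joins C6 to C7; mainly the Z alkene is expected, and the geometry is irrelevant because the double bond is saturated in the next step.

**Step 10**
Reactants: 16 Wittig alkene
Product: 17 4-{4-[2-(2-{[tert-butyl(dimethyl)silyl]oxy}ethyl)-1,3-dioxolan-2-yl]butyl}-2-methoxy-3-(methoxymethoxy)phenol
Conditions: H2 (1 atm), 10% Pd/C, EtOAc, rt
Reagents that add atoms: none
Why: heterogeneous hydrogenation saturates the styrene double bond and hydrogenolyses the aryl benzyl ether in one operation, while silyl ether, ketal and methoxymethyl ether are inert in neutral ethyl acetate.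

**Step 11**
Reactants: 18 methyl 2-methoxyacrylate
Product: 19 2-methoxyacrylic acid
Conditions: LiOH, THF–H2O, 0 °C → rt; then cold 1 M HCl to pH 3, extraction
Reagents that add atoms: lithium hydroxide [Li+].[OH-]
Why: saponification of the methyl ester followed by brief cold acidification should give the free acid with the enol ether intact.

**Step 12**
Reactants: 17 phenol; 19 2-methoxyacrylic acid
Product: 20 4-{4-[2-(2-{[tert-butyl(dimethyl)silyl]oxy}ethyl)-1,3-dioxolan-2-yl]butyl}-2-methoxy-3-(methoxymethoxy)phenyl 2-methoxyprop-2-enoate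
Conditions: DCC, DMAP (cat.), BHT (trace), CH2Cl2, 0 °C → rt
Reagents that add atoms: none
Why: Steglich esterification acylates the only free hydroxyl, the phenol, under neutral conditions that suit the ketal, the silyl ether and the enol ether of the acid.

**Step 13**
Reactants: 20 aryl 2-methoxyacrylate
Product: 21 tert-butyl{2-[2-(4-{3-methoxy-4-[(3-methoxybuta-1,3-dien-2-yl)oxy]-2-(methoxymethoxy)phenyl}butyl)-1,3-dioxolan-2-yl]ethoxy}dimethylsilane
Conditions: Cp2TiMe2 (3 equiv), toluene–THF, 70 °C, dark; basic alumina filtration
Reagents that add atoms: dimethyltitanocene C[Ti](C)(C1C=CC=C1)C1C=CC=C1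
Why: Petasis methylenation converts the ester carbonyl into the enol ether through an oxatitanacyclobutane, a reaction established for aryl esters and for conjugated esters (which give 2-alkoxydienes); the substrate carries no other carbonyl group and no alkyne, and ketal, silyl ether and acetal ether are inert to Cp2Ti=CH2.

**Step 14**
Reactants: 21 dienyl ether silyl ether
Product: 22 2-[2-(4-{3-methoxy-4-[(3-methoxybuta-1,3-dien-2-yl)oxy]-2-(methoxymethoxy)phenyl}butyl)-1,3-dioxolan-2-yl]ethanol
Conditions: Bu4NF, THF, 0 °C; H2O work-up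
Reagents that add atoms: none
Why: fluoride cleaves the primary silyl ether under basic conditions that the acid-sensitive bis(enol ether) diene tolerates.

**Step 15**
Reactants: 22 dienyl ether alcohol
Product: 23 2-[2-(4-{3-methoxy-4-[(3-methoxybuta-1,3-dien-2-yl)oxy]-2-(methoxymethoxy)phenyl}butyl)-1,3-dioxolan-2-yl]acetaldehyde
Conditions: n-Pr4N[RuO4] (5 mol %), NMO, 4 Å sieves, CH2Cl2, rt
Reagents that add atoms: none
Why: Ley–Griffith oxidation stops at the aldehyde under neutral conditions that spare enol ethers, ketal and acetal ether.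

**Step 16**
Reactants: 23 dienyl ether aldehyde
Product: 24 1-[2-(4-{3-methoxy-4-[(3-methoxybuta-1,3-dien-2-yl)oxy]-2-(methoxymethoxy)phenyl}butyl)-1,3-dioxolan-2-yl]but-3-yn-2-ol (racemic)
Conditions: HC≡CMgBr, THF, −78 → 0 °C; then pH 7 buffer
Reagents that add atoms: ethynylmagnesium bromide C#C[Mg]Br
Why: Grignard addition of the acetylide to the aldehyde at low temperature gives the secondary propargylic alcohol as a racemate, whose new stereocentre does not matter because it is oxidised away in the next step.

**Step 17**
Reactants: 24 propargylic alcohol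
Product: 25 1-[2-(4-{3-methoxy-4-[(3-methoxybuta-1,3-dien-2-yl)oxy]-2-(methoxymethoxy)phenyl}butyl)-1,3-dioxolan-2-yl]but-3-yn-2-one
Conditions: activated MnO2 (excess), CH2Cl2, rt; filtration, solution kept dilute and cold
Reagents that add atoms: none
Why: activated MnO2 oxidises propargylic alcohols selectively under neutral heterogeneous conditions, giving the terminal ynone without acid or amine base that would harm the diene or the ynone.

**Step 18**
Reactants: 25 dienyl ether ynone
Product: 27 1-oxojuglanin A 3-(ethylene ketal) O-methoxymethyl ether, via cyclohexadiene cycloadduct 26 (not isolated)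
Conditions: slow addition to toluene (final about 1 mM), BHT, 110 °C; then rt, DDQ (1.2 equiv), same flask
Reagents that add atoms: none
Why: Proposed new method: on heating at high dilution the electron-rich 2-aryloxy-3-methoxybutadiene and the tethered terminal ynone should combine in a concerted, normal-electron-demand [4+2] cycloaddition to the 1,4-cyclohexadiene 26, whose doubly allylic CH2 groups then lose hydride and a proton to DDQ so that ring A becomes aromatic; the closest known reaction types are type 2 intramolecular Diels–Alder reactions of dienes tethered at C2, which give meta-bridged rings, and the intermolecular cycloaddition of 2,3-dialkoxybutadienes with ynones followed by dehydrogenation to arenes. Ring A (six-membered) closes by the cycloaddition itself through the C(a)–C(b) and C(e)–C(f) bonds, and the 15-membered ring closes in the same event as the meta bridge between C(a) and C(c), a macrocyclisation in the bridged mode in which ring B, the ether oxygen and the seven-carbon chain are the tether. No lasting stereocentre is formed, since C(b) and C(e) of 26 are CH2 groups that are aromatised. The step needs regioselectivity (terminal alkyne carbon to C(e)) and it needs cyclisation to outrun oligomerisation: the first should follow because methoxy is the stronger donor and places the larger HOMO coefficient on its neighbouring methylene, which pairs with the β carbon of the ynone (para rule), and because the seven-carbon chain cannot comfortably span para positions on both rings; the second is addressed by slow addition to hot toluene at about 1 mM. The ring being formed is not yet a flat arene in the transition state, which should ease the strain that burdens closures of this cyclophane at the aromatic stage, and the C3 ketal adds a gem-disubstituent effect.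

**Step 19**
Reactants: 27 macrocyclic aryl ketone
Product: 28 1-hydroxyjuglanin A 3-(ethylene ketal) O-methoxymethyl ether (racemic at C1)
Conditions: NaBH4, MeOH–THF, 0 °C
Reagents that add atoms: none
Why: borohydride reduction of the aryl ketone gives the benzylic alcohol (its configuration is irrelevant because C1 becomes CH2), with ketal and acetal ether untouched.

**Step 20**
Reactants: 28 macrocyclic benzylic alcohol
Product: 29 juglanin A 3-(ethylene ketal) O-methoxymethyl ether
Conditions: H2 (1 atm), 10% Pd/C, EtOAc–AcOH (10:1), rt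
Reagents that add atoms: none
Why: catalytic hydrogenolysis of the benzylic C–O bond is eased by the para methoxy group of ring A and the acetic acid co-solvent, while the diaryl ether, ketal and methoxymethyl ether should survive these mild conditions.

**Step 21**
Reactants: 29 juglanin A 3-(ethylene ketal) O-methoxymethyl ether
Product: 30 juglanin A
Conditions: 2 M HCl, THF, 40 °C
Reagents that add atoms: water O
Why: aqueous acid hydrolyses the dioxolane to the C3 ketone and the methoxymethyl acetal to the free phenol in one operation, giving the achiral target.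

**Compound list**
1 | 2-methoxyresorcinol (2-methoxybenzene-1,3-diol) | COc1c(O)cccc1O | starting material
2 | N-[(2,4-dihydroxy-3-methoxyphenyl)methylidene]-N-methylmethanaminium chloride | C[N+](C)=Cc1ccc(O)c(OC)c1O.[Cl-] | intermediate
3 | 2,4-dihydroxy-3-methoxybenzaldehyde | O=Cc1ccc(O)c(OC)c1O | intermediate
4 | 4-(benzyloxy)-2-hydroxy-3-methoxybenzaldehyde | O=Cc1ccc(OCc2ccccc2)c(OC)c1O | intermediate
5 | 4-(benzyloxy)-3-methoxy-2-(methoxymethoxy)benzaldehyde | O=Cc1ccc(OCc2ccccc2)c(OC)c1OCOC | intermediate
6 | 4-chlorobutanoyl chloride | O=C(Cl)CCCCl | starting material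
7 | Meldrum's acid (2,2-dimethyl-1,3-dioxane-4,6-dione) | CC1(C)OC(=O)CC(=O)O1 | starting material
8 | 5-(4-chlorobutanoyl)-2,2-dimethyl-1,3-dioxane-4,6-dione | CC1(C)OC(=O)C(C(=O)CCCCl)C(=O)O1 | intermediate
9 | methyl 6-chloro-3-oxohexanoate | COC(=O)CC(=O)CCCCl | intermediate
10 | methyl 2-[2-(3-chloropropyl)-1,3-dioxolan-2-yl]acetate | COC(=O)CC1(CCCCl)OCCO1 | intermediate
11 | 2-[2-(3-chloropropyl)-1,3-dioxolan-2-yl]ethanol | OCCC1(CCCCl)OCCO1 | intermediate
12 | tert-butyl{2-[2-(3-chloropropyl)-1,3-dioxolan-2-yl]ethoxy}dimethylsilane | CC(C)(C)[Si](C)(C)OCCC1(CCCCl)OCCO1 | intermediate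
13 | tert-butyl{2-[2-(3-iodopropyl)-1,3-dioxolan-2-yl]ethoxy}dimethylsilane | CC(C)(C)[Si](C)(C)OCCC1(CCCI)OCCO1 | intermediate
14 | {3-[2-(2-{[tert-butyl(dimethyl)silyl]oxy}ethyl)-1,3-dioxolan-2-yl]propyl}triphenylphosphonium iodide | CC(C)(C)[Si](C)(C)OCCC1(CCC[P+](c2ccccc2)(c2ccccc2)c2ccccc2)OCCO1.[I-] | intermediate
15 | phosphonium ylide of 14 (triphenylphosphoranylidene at the former P–CH2 carbon) | CC(C)(C)[Si](C)(C)OCCC1(CCC=P(c2ccccc2)(c2ccccc2)c2ccccc2)OCCO1 | intermediate
16 | 1-(benzyloxy)-4-[(1Z)-4-{2-[2-(tert-butyldimethylsilyloxy)ethyl]-1,3-dioxolan-2-yl}but-1-en-1-yl]-2-methoxy-3-(methoxymethoxy)benzene (Z drawn; E isomer equally usable) | COCOc1c(/C=C\CCC2(CCO[Si](C)(C)C(C)(C)C)OCCO2)ccc(OCc2ccccc2)c1OC | intermediate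
17 | 4-{4-[2-(2-{[tert-butyl(dimethyl)silyl]oxy}ethyl)-1,3-dioxolan-2-yl]butyl}-2-methoxy-3-(methoxymethoxy)phenol | COCOc1c(CCCCC2(CCO[Si](C)(C)C(C)(C)C)OCCO2)ccc(O)c1OC | intermediate
18 | methyl 2-methoxyacrylate | C=C(OC)C(=O)OC | starting material
19 | 2-methoxyacrylic acid (2-methoxyprop-2-enoic acid) | C=C(OC)C(=O)O | intermediate
20 | 4-{4-[2-(2-{[tert-butyl(dimethyl)silyl]oxy}ethyl)-1,3-dioxolan-2-yl]butyl}-2-methoxy-3-(methoxymethoxy)phenyl 2-methoxyprop-2-enoate | C=C(OC)C(=O)Oc1ccc(CCCCC2(CCO[Si](C)(C)C(C)(C)C)OCCO2)c(OCOC)c1OC | intermediate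
21 | tert-butyl{2-[2-(4-{3-methoxy-4-[(3-methoxybuta-1,3-dien-2-yl)oxy]-2-(methoxymethoxy)phenyl}butyl)-1,3-dioxolan-2-yl]ethoxy}dimethylsilane | C=C(OC)C(=C)Oc1ccc(CCCCC2(CCO[Si](C)(C)C(C)(C)C)OCCO2)c(OCOC)c1OC | intermediate
22 | 2-[2-(4-{3-methoxy-4-[(3-methoxybuta-1,3-dien-2-yl)oxy]-2-(methoxymethoxy)phenyl}butyl)-1,3-dioxolan-2-yl]ethanol | C=C(OC)C(=C)Oc1ccc(CCCCC2(CCO)OCCO2)c(OCOC)c1OC | intermediate
23 | 2-[2-(4-{3-methoxy-4-[(3-methoxybuta-1,3-dien-2-yl)oxy]-2-(methoxymethoxy)phenyl}butyl)-1,3-dioxolan-2-yl]acetaldehyde | C=C(OC)C(=C)Oc1ccc(CCCCC2(CC=O)OCCO2)c(OCOC)c1OC | intermediate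
24 | 1-[2-(4-{3-methoxy-4-[(3-methoxybuta-1,3-dien-2-yl)oxy]-2-(methoxymethoxy)phenyl}butyl)-1,3-dioxolan-2-yl]but-3-yn-2-ol (racemic) | C=C(OC)C(=C)Oc1ccc(CCCCC2(CC(O)C#C)OCCO2)c(OCOC)c1OC | intermediate
25 | 1-[2-(4-{3-methoxy-4-[(3-methoxybuta-1,3-dien-2-yl)oxy]-2-(methoxymethoxy)phenyl}butyl)-1,3-dioxolan-2-yl]but-3-yn-2-one | C=C(OC)C(=C)Oc1ccc(CCCCC2(CC(=O)C#C)OCCO2)c(OCOC)c1OC | intermediate
26 | cyclohexa-1,4-diene cycloadduct (ring A with C(a)=C(f) and C(c)=C(d) double bonds, C(b) and C(e) as CH2; bridged from C(a) through the C1 ketone, the C3 ethylene ketal, four CH2, ring B and the ether oxygen to C(c)) | COC1=C2CC(=CC1)C(=O)CC1(OCCO1)CCCCc1ccc(O2)c(OC)c1OCOC | intermediate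
27 | 1-oxojuglanin A 3-(ethylene ketal) O-methoxymethyl ether | COc1ccc2cc1Oc1ccc(c(OCOC)c1OC)CCCCC1(OCCO1)CC2=O | intermediate
28 | 1-hydroxyjuglanin A 3-(ethylene ketal) O-methoxymethyl ether (racemic at C1) | COc1ccc2cc1Oc1ccc(c(OCOC)c1OC)CCCCC1(OCCO1)CC2O | intermediate
29 | juglanin A 3-(ethylene ketal) O-methoxymethyl ether | COc1ccc2cc1Oc1ccc(c(OCOC)c1OC)CCCCC1(OCCO1)CC2 | intermediate
30 | juglanin A | COc1ccc2cc1Oc1ccc(c(O)c1OC)CCCCC(=O)CC2 | target

**Count**
Total: 21 steps. Longest linear sequence: 17 steps (steps 4–10 and 12–21, from 4-chlorobutanoyl chloride and Meldrum's acid).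

**Steps most likely to fail**

Step 18 (proposed new method). The cycloaddition may not close the large ring: intermolecular cycloaddition and oligomerisation, or thermal loss of the ynone, may outrun cyclisation, or the addition may take the other orientation. The fallback closes the macrocycle by the classical copper-mediated diaryl ether synthesis. It sets out from phenol 17 and comes back at 29. Fluoride desilylation of 17 gives the phenol alcohol F1, and iodine, PPh3 and imidazole convert its primary hydroxyl into the iodide F2. The phenol of the iodide is deprotonated with i-PrMgCl. Li2CuCl4-catalysed coupling with (3-bromo-4-methoxyphenyl)magnesium chloride F3, made from 2-bromo-4-iodoanisole and i-PrMgCl by iodine–magnesium exchange, then gives the linear bromo phenol F4. Intramolecular Ullmann etherification (CuO, K2CO3, pyridine, reflux, high dilution) then gives 29, which enters step 21.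

Step 13. The oxatitanacyclobutane may collapse with expulsion of the phenoxide (acyl cleavage), or the acrylate may polymerise at 70 °C before it is methylenated. The fallback moves the carbonyl to the other diene carbon so that an ordinary methyl ester is methylenated. It sets out from phenol 17 and comes back at 21. Heating 17 with methyl 2,3-dibromopropanoate and K2CO3 in acetone (elimination, conjugate addition of the phenoxide, elimination) gives the methyl 2-aryloxyacrylate F5. Methylenation of its methyl ester with Cp2TiMe2 gives the same diene 21.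

Step 17. The terminal ynone may be consumed as it forms, by cycloaddition with the diene of a second molecule during handling or by decomposition on the oxide surface. The fallback carries the alkyne silylated until the moment of use. It sets out from aldehyde 23 and comes back at 25. Addition of LiC≡CSiMe3 gives the silylated propargylic alcohol F6, and Dess–Martin periodinane with pyridine gives the silyl ynone F7, which is a far poorer dienophile and can be stored. Na2B4O7·10H2O in aqueous methanol removes silicon just before cyclisation, and the solution of 25 is fed directly into step 18.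

**Further compounds**
F1 | step 18 | 4-{4-[2-(2-hydroxyethyl)-1,3-dioxolan-2-yl]butyl}-2-methoxy-3-(methoxymethoxy)phenol | COCOc1c(CCCCC2(CCO)OCCO2)ccc(O)c1OC
F2 | step 18 | 4-{4-[2-(2-iodoethyl)-1,3-dioxolan-2-yl]butyl}-2-methoxy-3-(methoxymethoxy)phenol | COCOc1c(CCCCC2(CCI)OCCO2)ccc(O)c1OC
F3 | step 18 | (3-bromo-4-methoxyphenyl)magnesium chloride | COc1ccc([Mg]Cl)cc1Br
F4 | step 18 | 4-(4-{2-[2-(3-bromo-4-methoxyphenyl)ethyl]-1,3-dioxolan-2-yl}butyl)-2-methoxy-3-(methoxymethoxy)phenol | COCOc1c(CCCCC2(CCc3ccc(OC)c(Br)c3)OCCO2)ccc(O)c1OC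
F5 | step 13 | methyl 2-(4-{4-[2-(2-{[tert-butyl(dimethyl)silyl]oxy}ethyl)-1,3-dioxolan-2-yl]butyl}-2-methoxy-3-(methoxymethoxy)phenoxy)prop-2-enoate | C=C(Oc1ccc(CCCCC2(CCO[Si](C)(C)C(C)(C)C)OCCO2)c(OCOC)c1OC)C(=O)OC
F6 | step 17 | 1-[2-(4-{3-methoxy-4-[(3-methoxybuta-1,3-dien-2-yl)oxy]-2-(methoxymethoxy)phenyl}butyl)-1,3-dioxolan-2-yl]-4-(trimethylsilyl)but-3-yn-2-ol (racemic) | C=C(OC)C(=C)Oc1ccc(CCCCC2(CC(O)C#C[Si](C)(C)C)OCCO2)c(OCOC)c1OC
F7 | step 17 | 1-[2-(4-{3-methoxy-4-[(3-methoxybuta-1,3-dien-2-yl)oxy]-2-(methoxymethoxy)phenyl}butyl)-1,3-dioxolan-2-yl]-4-(trimethylsilyl)but-3-yn-2-one | C=C(OC)C(=C)Oc1ccc(CCCCC2(CC(=O)C#C[Si](C)(C)C)OCCO2)c(OCOC)c1OC
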